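**Strategy.** The synthesis rests on cutting the chromone of unit 1 at O1–C8a, C4–C4a and O1–C2. Ring A of that unit has its pyranone oxygen on C8a and the C4 carbonyl on the neighbouring C4a, with the C5 oxygen next to it. This is the pattern a 3,5-dialkoxybenzyne produces when it takes up oxygen and acyl across its triple bond. In a single operation the aryne inserts into the C–O bond of an arylpropiolic acid and ring C closes. The acid precursor already contains the whole unit 2 flavone, bonded through C8 to C3' of the propiolic acid aryl ring, with its 7-oxygen as methyl ether and every other phenol as isopropyl ether. BCl3 finally cleaves the isopropyl ethers.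

Key step: step 14

Assumption: the target has no stereocentre and its biaryl axis is left undefined, so no stereocontrol is planned; unit 1 is the flavone joined at C3' of its ring B, unit 2 the flavone joined at C8; acetophenone 1 is taken as a catalogue compound.

**Step 1**
Reactants: 1 2',6'-dihydroxy-4'-methoxyacetophenone
Product: 2 2'-hydroxy-6'-isopropoxy-4'-methoxyacetophenone
Conditions: 2-bromopropane (1.2 equiv), K2CO3 (1.5 equiv), DMF, 50 °C
Reagents that add atoms: 2-bromopropane, CC(C)Br
Why: Williamson etherification; the two phenols are equivalent, and after the first alkylation the remaining OH is locked in a hydrogen-bonded chelate with the ketone and reacts far more slowly, so the mono-ether should predominate.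

**Step 2**
Reactants: 2 2'-hydroxy-6'-isopropoxy-4'-methoxyacetophenone
Product: 3 2'-hydroxy-3'-iodo-6'-isopropoxy-4'-methoxyacetophenone
Conditions: NIS (1.0 equiv), TFA (cat.), MeCN, 0 °C to rt
Reagents that add atoms: N-iodosuccinimide, O=C1CCC(=O)N1I
Why: Electrophilic aromatic iodination of a phloroglucinol-type ring; C3' (between OH and OMe) is open, whereas C5' is screened by the isopropyl group that the ortho acetyl turns toward it, so iodine should enter ortho to the free phenol, at the carbon that becomes C8 of unit 2.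

**Step 3**
Reactants: 3 2'-hydroxy-3'-iodo-6'-isopropoxy-4'-methoxyacetophenone; 4 4-isopropoxybenzaldehyde
Product: 5 (E)-1-(2-hydroxy-3-iodo-6-isopropoxy-4-methoxyphenyl)-3-(4-isopropoxyphenyl)prop-2-en-1-one
Conditions: KOH (50% aq), EtOH, rt
Reagents that add atoms: none
Why: Claisen–Schmidt aldol condensation of an aryl methyl ketone with a non-enolisable aldehyde; E1cB dehydration should give the conjugated enone as its thermodynamically preferred E isomer.

**Step 4**
Reactants: 5 (E)-1-(2-hydroxy-3-iodo-6-isopropoxy-4-methoxyphenyl)-3-(4-isopropoxyphenyl)prop-2-en-1-one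
Product: 7 8-iodo-5-isopropoxy-2-(4-isopropoxyphenyl)-7-methoxy-4H-chromen-4-one, via flavanone 6 (not isolated)
Conditions: I2 (10 mol %), DMSO, 130 °C
Reagents that add atoms: none
Why: Oxidative cyclisation of a 2'-hydroxychalcone; 6-endo-trig oxa-Michael closure gives the racemic flavanone 6, which is iodinated at C3 and loses HI, while DMSO reoxidises iodide so that iodine stays catalytic and the aryl iodide and ethers are untouched.

**Step 5**
Reactants: 8 3-bromo-4-hydroxybenzaldehyde
Product: 9 3-bromo-4-isopropoxybenzaldehyde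
Conditions: 2-bromopropane (1.5 equiv), K2CO3, DMF, 60 °C
Reagents that add atoms: 2-bromopropane, CC(C)Br
Why: Williamson etherification of an acidic, formyl-activated phenol, which alkylates cleanly on oxygen.

**Step 6**
Reactants: 9 3-bromo-4-isopropoxybenzaldehyde
Product: 10 4-isopropoxy-3-(4,4,5,5-tetramethyl-1,3,2-dioxaborolan-2-yl)benzaldehyde
Conditions: B2pin2, Pd(dppf)Cl2 (3 mol %), KOAc, 1,4-dioxane, 90 °C
Reagents that add atoms: bis(pinacolato)diboron, CC1(C)OB(OC1(C)C)B1OC(C)(C)C(C)(C)O1
Why: Miyaura borylation; the aryl bromide adds to zerovalent palladium, acetate mediates boryl transfer but is too weak a base to trigger biaryl homocoupling, and the aldehyde is tolerated.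

**Step 7**
Reactants: 7 8-iodo-5-isopropoxy-2-(4-isopropoxyphenyl)-7-methoxy-4H-chromen-4-one; 10 4-isopropoxy-3-(4,4,5,5-tetramethyl-1,3,2-dioxaborolan-2-yl)benzaldehyde
Product: 11 4-isopropoxy-3-[5-isopropoxy-2-(4-isopropoxyphenyl)-7-methoxy-4-oxo-4H-chromen-8-yl]benzaldehyde
Conditions: Pd(OAc)2 (5 mol %), SPhos (10 mol %), K3PO4, toluene/H2O, 90 °C
Reagents that add atoms: none
Why: Suzuki–Miyaura coupling; the aryl iodide undergoes oxidative addition readily, and the bulky dialkylbiarylphosphine supports transmetalation and reductive elimination for a biaryl with three ortho substituents, while the formyl group and the chromone are inert to aqueous phosphate.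

**Step 8**
Reactants: 11 4-isopropoxy-3-[5-isopropoxy-2-(4-isopropoxyphenyl)-7-methoxy-4-oxo-4H-chromen-8-yl]benzaldehyde
Product: 12 8-(5-ethynyl-2-isopropoxyphenyl)-5-isopropoxy-2-(4-isopropoxyphenyl)-7-methoxy-4H-chromen-4-one
Conditions: dimethyl (1-diazo-2-oxopropyl)phosphonate, K2CO3, MeOH/THF, 0 °C to rt
Reagents that add atoms: dimethyl (1-diazo-2-oxopropyl)phosphonate, COP(=O)(OC)C(=[N+]=[N-])C(C)=O
Why: Seyferth–Gilbert homologation in its Ohira–Bestmann form; it turns the aryl aldehyde into the terminal alkyne under carbonate in methanol, so no alkyllithium, which would attack the chromone of unit 2, is needed.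

**Step 9**
Reactants: 12 8-(5-ethynyl-2-isopropoxyphenyl)-5-isopropoxy-2-(4-isopropoxyphenyl)-7-methoxy-4H-chromen-4-one
Product: 14 3-{4-isopropoxy-3-[5-isopropoxy-2-(4-isopropoxyphenyl)-7-methoxy-4-oxo-4H-chromen-8-yl]phenyl}prop-2-ynoic acid, via cesium propiolate 13 (not isolated)
Conditions: CO2 (2 atm), AgI (2 mol %), Cs2CO3 (1.5 equiv), DMF, 50 °C; then 1 M HCl, 0 °C
Reagents that add atoms: carbon dioxide, O=C=O
Why: Silver-catalysed C–H carboxylation of a terminal alkyne; a silver acetylide formed with carbonate inserts CO2 to give the cesium propiolate, and cold acidification should free the acid without decarboxylation and without any strong base touching the chromone.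

**Step 10**
Reactants: 15 phloroglucinol
Product: 16 3,5-diisopropoxyphenol
Conditions: 2-bromopropane (2.1 equiv), K2CO3, DMF, 60 °C; chromatography
Reagents that add atoms: 2-bromopropane, CC(C)Br
Why: Williamson etherification stopped at the diether stage; the alkylation is statistical, so the diether is separated from mono- and tri-ether, which is acceptable for a first step on a cheap symmetric phenol.

**Step 11**
Reactants: 16 3,5-diisopropoxyphenol
Product: 17 3,5-diisopropoxyphenyl N-isopropylcarbamate
Conditions: i-PrNCO, Et3N (cat.), CH2Cl2, rt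
Reagents that add atoms: isopropyl isocyanate, CC(C)N=C=O
Why: Amine-catalysed addition of the phenol to the isocyanate (carbamoylation) installs a strong ortho-directing group that can later be removed under mild base.

**Step 12**
Reactants: 17 3,5-diisopropoxyphenyl N-isopropylcarbamate
Product: 21 3,5-diisopropoxy-2-(trimethylsilyl)phenyl N-isopropylcarbamate, via N-silyl carbamate 18 (not isolated), via aryllithium 19 (not isolated), via bis-silyl carbamate 20 (not isolated)
Conditions: TBSOTf, TMEDA, Et2O, 0 °C to rt; n-BuLi (2 equiv), TMEDA, −78 °C; TMSCl, −78 °C to rt; aq NaHSO4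
Reagents that add atoms: chlorotrimethylsilane, C[Si](C)(C)Cl
Why: Directed ortho-metalation; temporary N-silylation masks the N–H, the carbamate then steers lithiation to C2, which is also ortho to an isopropoxy group, the low temperature holds back anionic Fries migration, TMSCl traps the aryllithium and the N–Si bond is hydrolysed on acidic work-up.

**Step 13**
Reactants: 21 3,5-diisopropoxy-2-(trimethylsilyl)phenyl N-isopropylcarbamate
Product: 23 3,5-diisopropoxy-2-(trimethylsilyl)phenyl trifluoromethanesulfonate, via silylphenol 22 (not isolated)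
Conditions: DBU, Et2NH, MeCN, 40 °C; then PhNTf2, rt
Reagents that add atoms: N-phenylbis(trifluoromethanesulfonimide), O=S(=O)(N(c1ccccc1)S(=O)(=O)C(F)(F)F)C(F)(F)F
Why: E1cB cleavage of the N–H carbamate releases the phenoxide and isopropyl isocyanate, which diethylamine scavenges as a urea, and the phenoxide is triflated in the same pot by a sulfonimide mild enough to leave the C–Si bond intact.

**Step 14**
Reactants: 14 3-{4-isopropoxy-3-[5-isopropoxy-2-(4-isopropoxyphenyl)-7-methoxy-4-oxo-4H-chromen-8-yl]phenyl}prop-2-ynoic acid; 23 3,5-diisopropoxy-2-(trimethylsilyl)phenyl trifluoromethanesulfonate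
Product: 26 penta-O-isopropyl derivative of the target, via 3,5-diisopropoxybenzyne 24 (not isolated), via 2-hydroxyaryl ynone 25 (not isolated)
Conditions: 23 (1.5 equiv), CsF (4 equiv), THF, 125 °C, sealed tube
Reagents that add atoms: none
Why: Fluoride attacks silicon in 23 and expels triflate to give aryne 24, and the cesium carboxylate of 14 adds through oxygen to the aryne carbon remote from the flanking isopropoxy group, because that inductively withdrawing substituent distorts the triple bond and stabilises the aryl anion developing beside it. The anion then attacks its own ester carbonyl through a four-membered transition state, and ring opening delivers the 2-oxidoaryl ynone 25, the net result being insertion of the aryne into the acid C–O bond (forming O1–C8a and C4–C4a). The closest known reaction type is the fluoride-mediated C–O insertion of arynes into carboxylic acids, which is documented to carry arylpropiolic acids on to flavones. The pyranone closes by 6-endo-dig oxa-Michael addition of the phenoxide to the ynone (forming O1–C2), followed by protonation at C3. No stereocentre is formed. The step needs regioselective capture of the aryne, secured by the alkoxy group next to the triple bond, which ends up as the C5 oxygen of ring A, and acyl transfer faster than protonation of the aryl anion, secured by using the cesium carboxylate in hot aprotic THF.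

**Step 15**
Reactants: 26 penta-O-isopropyl derivative of the target
Product: 27 target
Conditions: BCl3 (excess), CH2Cl2, −78 to 0 °C; then MeOH, H2O
Reagents that add atoms: none
Why: Lewis-acid ether cleavage; boron coordinates each ether oxygen and chloride captures the secondary isopropyl group, which is much faster than for a methyl ether, and the 7-OMe of unit 2 is not peri to the carbonyl and has no chelation assistance, so it should survive while all five isopropyl ethers fall.

**Compound list**
1 | 2',6'-dihydroxy-4'-methoxyacetophenone | CC(=O)c1c(O)cc(OC)cc1O | starting material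
2 | 2'-hydroxy-6'-isopropoxy-4'-methoxyacetophenone | CC(=O)c1c(O)cc(OC)cc1OC(C)C | intermediate
3 | 2'-hydroxy-3'-iodo-6'-isopropoxy-4'-methoxyacetophenone | CC(=O)c1c(O)c(I)c(OC)cc1OC(C)C | intermediate
4 | 4-isopropoxybenzaldehyde | CC(C)Oc1ccc(C=O)cc1 | starting material
5 | (E)-1-(2-hydroxy-3-iodo-6-isopropoxy-4-methoxyphenyl)-3-(4-isopropoxyphenyl)prop-2-en-1-one | O=C(/C=C/c1ccc(OC(C)C)cc1)c1c(O)c(I)c(OC)cc1OC(C)C | intermediate
6 | 8-iodo-5-isopropoxy-2-(4-isopropoxyphenyl)-7-methoxychroman-4-one (racemic) | COc1cc(OC(C)C)c2c(c1I)OC(c1ccc(OC(C)C)cc1)CC2=O | intermediate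
7 | 8-iodo-5-isopropoxy-2-(4-isopropoxyphenyl)-7-methoxy-4H-chromen-4-one (unit 2 iodide) | COc1cc(OC(C)C)c2c(=O)cc(-c3ccc(OC(C)C)cc3)oc2c1I | intermediate
8 | 3-bromo-4-hydroxybenzaldehyde | O=Cc1ccc(O)c(Br)c1 | starting material
9 | 3-bromo-4-isopropoxybenzaldehyde | O=Cc1ccc(OC(C)C)c(Br)c1 | intermediate
10 | 4-isopropoxy-3-(4,4,5,5-tetramethyl-1,3,2-dioxaborolan-2-yl)benzaldehyde | O=Cc1ccc(OC(C)C)c(B2OC(C)(C)C(C)(C)O2)c1 | intermediate
11 | 4-isopropoxy-3-[5-isopropoxy-2-(4-isopropoxyphenyl)-7-methoxy-4-oxo-4H-chromen-8-yl]benzaldehyde | O=Cc1ccc(OC(C)C)c(c1)-c1c(OC)cc(OC(C)C)c2c(=O)cc(-c3ccc(OC(C)C)cc3)oc12 | intermediate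
12 | 8-(5-ethynyl-2-isopropoxyphenyl)-5-isopropoxy-2-(4-isopropoxyphenyl)-7-methoxy-4H-chromen-4-one | C#Cc1ccc(OC(C)C)c(c1)-c1c(OC)cc(OC(C)C)c2c(=O)cc(-c3ccc(OC(C)C)cc3)oc12 | intermediate
13 | cesium 3-{4-isopropoxy-3-[5-isopropoxy-2-(4-isopropoxyphenyl)-7-methoxy-4-oxo-4H-chromen-8-yl]phenyl}prop-2-ynoate | [Cs+].[O-]C(=O)C#Cc1ccc(OC(C)C)c(c1)-c1c(OC)cc(OC(C)C)c2c(=O)cc(-c3ccc(OC(C)C)cc3)oc12 | intermediate
14 | 3-{4-isopropoxy-3-[5-isopropoxy-2-(4-isopropoxyphenyl)-7-methoxy-4-oxo-4H-chromen-8-yl]phenyl}prop-2-ynoic acid | OC(=O)C#Cc1ccc(OC(C)C)c(c1)-c1c(OC)cc(OC(C)C)c2c(=O)cc(-c3ccc(OC(C)C)cc3)oc12 | intermediate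
15 | phloroglucinol | Oc1cc(O)cc(O)c1 | starting material
16 | 3,5-diisopropoxyphenol | CC(C)Oc1cc(O)cc(OC(C)C)c1 | intermediate
17 | 3,5-diisopropoxyphenyl N-isopropylcarbamate | CC(C)NC(=O)Oc1cc(OC(C)C)cc(OC(C)C)c1 | intermediate
18 | 3,5-diisopropoxyphenyl N-(tert-butyldimethylsilyl)-N-isopropylcarbamate | CC(C)N(C(=O)Oc1cc(OC(C)C)cc(OC(C)C)c1)[Si](C)(C)C(C)(C)C | intermediate
19 | {2-[N-(tert-butyldimethylsilyl)-N-isopropylcarbamoyloxy]-4,6-diisopropoxyphenyl}lithium | [Li]c1c(OC(=O)N(C(C)C)[Si](C)(C)C(C)(C)C)cc(OC(C)C)cc1OC(C)C | intermediate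
20 | 3,5-diisopropoxy-2-(trimethylsilyl)phenyl N-(tert-butyldimethylsilyl)-N-isopropylcarbamate | CC(C)N(C(=O)Oc1cc(OC(C)C)cc(OC(C)C)c1[Si](C)(C)C)[Si](C)(C)C(C)(C)C | intermediate
21 | 3,5-diisopropoxy-2-(trimethylsilyl)phenyl N-isopropylcarbamate | CC(C)NC(=O)Oc1cc(OC(C)C)cc(OC(C)C)c1[Si](C)(C)C | intermediate
22 | 3,5-diisopropoxy-2-(trimethylsilyl)phenol | C[Si](C)(C)c1c(O)cc(OC(C)C)cc1OC(C)C | intermediate
23 | 3,5-diisopropoxy-2-(trimethylsilyl)phenyl trifluoromethanesulfonate | C[Si](C)(C)c1c(OC(C)C)cc(OC(C)C)cc1OS(=O)(=O)C(F)(F)F | intermediate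
24 | 3,5-diisopropoxybenzyne (1,2-didehydro-3,5-diisopropoxybenzene) | CC(C)OC1=CC(OC(C)C)=CC#C1 | intermediate
25 | 1-(2-hydroxy-4,6-diisopropoxyphenyl)-3-{4-isopropoxy-3-[5-isopropoxy-2-(4-isopropoxyphenyl)-7-methoxy-4-oxo-4H-chromen-8-yl]phenyl}prop-2-yn-1-one | O=C(C#Cc1ccc(OC(C)C)c(c1)-c1c(OC)cc(OC(C)C)c2c(=O)cc(-c3ccc(OC(C)C)cc3)oc12)c1c(O)cc(OC(C)C)cc1OC(C)C | intermediate
26 | 8-[5-(5,7-diisopropoxy-4-oxo-4H-chromen-2-yl)-2-isopropoxyphenyl]-5-isopropoxy-2-(4-isopropoxyphenyl)-7-methoxy-4H-chromen-4-one | COc1cc(OC(C)C)c2c(=O)cc(-c3ccc(OC(C)C)cc3)oc2c1-c1cc(-c2cc(=O)c3c(OC(C)C)cc(OC(C)C)cc3o2)ccc1OC(C)C | intermediate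
27 | 8-[5-(5,7-dihydroxy-4-oxo-4H-chromen-2-yl)-2-hydroxyphenyl]-5-hydroxy-2-(4-hydroxyphenyl)-7-methoxy-4H-chromen-4-one | COc1cc(O)c2c(=O)cc(-c3ccc(O)cc3)oc2c1-c1cc(-c2cc(=O)c3c(O)cc(O)cc3o2)ccc1O | target

**Step count.** Total: 15 steps. Longest linear sequence: 9 steps (steps 1, 2, 3, 4, 7, 8, 9, 14, 15).

**Steps most likely to fail**

1. Step 14. The aryl anion may be protonated before it attacks the ester carbonyl, leaving the simple aryl ester. The propiolate may also lose CO2 at 125 °C, or the phenoxide may close in the 5-exo mode. The fallback builds ring C of unit 1 by the classical chalcone route; it sets out from aldehyde 11 and returns at 26. Commercial 2,4,6-trihydroxyacetophenone would be di-O-isopropylated (2-bromopropane, K2CO3, DMF) to 2'-hydroxy-4',6'-diisopropoxyacetophenone F1. Claisen–Schmidt condensation of this ketone with 11 (KOH, EtOH, rt) should give the unit 1 2'-hydroxychalcone F2. Catalytic I2 in DMSO at 130 °C should then close it through the unit 1 flavanone F3 (not isolated) and dehydrogenate it to 26.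

2. Step 7. Transmetalation between two hindered partners may be slow, so that protodeboronation of the electron-rich boronate and reduction of the iodide overtake the coupling. The fallback reverses the polarity of the coupling; it sets out from iodide 7 and returns at 11. Miyaura borylation of 7 (B2pin2, Pd(dppf)Cl2, KOAc, DMSO, 80 °C) should give the unit 2 8-boronic ester F4. This is then coupled with the unhindered, formyl-activated bromide 9 (Pd(OAc)2, SPhos, K3PO4, toluene/H2O) to give 11.

3. Step 12. Lithiation may be incomplete or stray to C4 between the two isopropoxy groups, the carbamoyl group may migrate to carbon (anionic Fries), or silylation of the crowded C2 anion may stall. The fallback replaces directed metalation by halogen–metal exchange with a 1,3 O-to-C silyl shift; it sets out from phenol 16 and returns at 23. Ortho-selective bromination (NBS, i-Pr2NH cat., CH2Cl2, −78 to 0 °C) should give 2-bromo-3,5-diisopropoxyphenol F5, separated from any para isomer. Silylation with HMDS (THF, reflux) gives (2-bromo-3,5-diisopropoxyphenoxy)trimethylsilane F6. n-BuLi (THF, −78 °C) exchanges bromine to form [2,4-diisopropoxy-6-(trimethylsilyloxy)phenyl]lithium F7. Silicon should then migrate from oxygen to carbon, giving the lithium salt of 22, which Tf2O traps as 23.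

**Further compounds**
F1 | step 14 | 2'-hydroxy-4',6'-diisopropoxyacetophenone | CC(=O)c1c(O)cc(OC(C)C)cc1OC(C)C
F2 | step 14 | (E)-1-(2-hydroxy-4,6-diisopropoxyphenyl)-3-{4-isopropoxy-3-[5-isopropoxy-2-(4-isopropoxyphenyl)-7-methoxy-4-oxo-4H-chromen-8-yl]phenyl}prop-2-en-1-one | O=C(/C=C/c1ccc(OC(C)C)c(c1)-c1c(OC)cc(OC(C)C)c2c(=O)cc(-c3ccc(OC(C)C)cc3)oc12)c1c(O)cc(OC(C)C)cc1OC(C)C
F3 | step 14 | 8-[5-(5,7-diisopropoxy-4-oxochroman-2-yl)-2-isopropoxyphenyl]-5-isopropoxy-2-(4-isopropoxyphenyl)-7-methoxy-4H-chromen-4-one (racemic) | O=C1CC(c2ccc(OC(C)C)c(c2)-c2c(OC)cc(OC(C)C)c3c(=O)cc(-c4ccc(OC(C)C)cc4)oc23)Oc2cc(OC(C)C)cc(OC(C)C)c12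
F4 | step 7 | 5-isopropoxy-2-(4-isopropoxyphenyl)-7-methoxy-8-(4,4,5,5-tetramethyl-1,3,2-dioxaborolan-2-yl)-4H-chromen-4-one | COc1cc(OC(C)C)c2c(=O)cc(-c3ccc(OC(C)C)cc3)oc2c1B1OC(C)(C)C(C)(C)O1
F5 | step 12 | 2-bromo-3,5-diisopropoxyphenol | CC(C)Oc1cc(O)c(Br)c(OC(C)C)c1
F6 | step 12 | (2-bromo-3,5-diisopropoxyphenoxy)trimethylsilane | CC(C)Oc1cc(O[Si](C)(C)C)c(Br)c(OC(C)C)c1
F7 | step 12 | [2,4-diisopropoxy-6-(trimethylsilyloxy)phenyl]lithium | CC(C)Oc1cc(O[Si](C)(C)C)c([Li])c(OC(C)C)c1
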